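## Structural features

The target is a germacrane sesquiterpenoid whose ten-membered carbocycle (C1–C10) is bridged by an oxygen between C3 and C10. C10, C1, C2, C3 and that oxygen therefore form a 3(2H)-furanone (C1 ketone, C2=C3 enol ether). A trans-fused α-methylene-γ-butyrolactone spans C7–C8 (ring oxygen on C8, exocyclic C11=C13, carbonyl C12). O6 carries the ester of (2S,3R)-2,3-dimethyloxirane-2-carboxylic acid. C4=C5 is a Z-trisubstituted alkene inside the ring, cross-conjugated with the furanone. C6, C7 and C8 are contiguous stereocentres (6R,7R,8S); C10 (R) is a quaternary ether carbon separated from them by the C9 methylene. The fragile groups are the α-methylene lactone (Michael acceptor), the glycidic ester, the allylic C6 ester and the β-oxygenated carbonyl relationships around C6–C8. The real difficulty is the ten-membered ring with a Z-alkene and a bridging enol ether, which resists direct cyclisation. The key step exploits the fact that C1 and C6 are both oxygenated and sit opposite each other. An imaginary C1–C6 bond divides the ring into ring B (C1, C6–C10, a p-menthane pattern) and ring A (C1–C6, a 4-hydroxycyclohex-2-enone that enforces Z at C4=C5). Cleaving the C1/C6 glycol of that decalin releases the ten-membered ring.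

## Logic of the disconnections

36 ⇒ 33. The O8–C12 acyl bond is cut and C12 lowered to the alcohol. The α-methylene lactone is the most electrophilic group and is best made last. The forward step must oxidise a primary allylic alcohol in the presence of the secondary O8–H and close the lactone without touching the epoxy ester.

33 ⇒ 32 ⇒ 26 + 30. Two O–Si bonds and then the O6–acyl bond are cut. This separates the side chain from the core and makes the route convergent. The esterification must acylate a hindered allylic alcohol without opening the oxirane, so O8 and O12 must still be blocked at that point.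

30 ⇒ 29 ⇒ 28 ⇒ 27. The oxirane C–O bonds are cut back to the E-alkene. Both side-chain stereocentres then come from one reagent-controlled epoxidation, which needs the allylic alcohol oxidation level as a handle.

26 ⇒ 25. The C6–H bond is cut. C6 is set after the ring exists, so it does not have to survive the fragmentation. The reduction must choose the C6 dienone carbonyl over the vinylogous ester at C1 and be controlled by the reagent.

25 ⇒ 24. The O10–C3 bond and the C2=C3 unsaturation are cut, giving a monocyclic 1,3-diketone with O10 silylated. This removes the only transannular bridge. The acid step must let O10 attack C3 and must spare the other silyl ethers.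

24 ⇒ 23. The C1–C6 bond is formed in the retrosynthetic sense. The medium ring becomes a cis-fused decalin whose two carbinol centres are lost again in the forward step, so only C7, C8 and C10 need to be correct. The forward step needs a single free cis-1,2-diol; therefore O10 is silylated before any tertiary hydroxyl exists at C1 or C6.

23 ⇒ 22. The C1–C2 bond is cut (aldol). Ring A becomes a side chain on ring B. The forward step needs a C1 ketone with no α-hydrogen and a methyl ketone held cis to it by the Z-alkene.

22 ⇒ 21 ⇒ 16 + 19. The C5–C6 bond is cut after adjusting C3 to the alcohol. This gives a four-carbon Z-alkenyl nucleophile and a ring-B 1,6-dione. The addition must take the less hindered C6 carbonyl, from the face away from the C7 substituent, and must outrun enolisation of the dione towards C7. Hence 16 is made under buffered conditions, not stored, and met with a non-basic organocerium reagent.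

19 ⇒ 17. The C4–CH3 and C5–I bonds are cut to an alkyne that already contains C2 and C3. The alkoxide must direct an anti carbometalation so that iodine ends cis to the carbinol carbon.

16 ⇒ 15 ⇒ 13. The C6 oxygen is removed. Because C10 is quaternary, the C1 ketone of 13 can enolise only towards C6, so regiochemistry is automatic.

13 ⇒ 12 ⇒ 11 ⇒ 10. The O10–Si bond is cut, C1 is returned to the carbinol, and the C9–H and C1–H bonds are cut back to an epoxy ketone. The tertiary C10–O bond then comes from an epoxide whose configuration is easy to control. The hydride must open at the secondary carbon C9.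

10 ⇒ 9 ⇒ 8. The O8–Si bond and the two epoxide C–O bonds are cut to a γ-hydroxy enone. The free C8 hydroxyl and the C7 substituent both steer the peroxide to the same face.

8 ⇒ 5 ⇒ 3. The C8–O bond is cut through the linear dienol ether of the enone. The oxygen must enter at the γ-carbon only and anti to the C7 substituent.

3 ⇒ 2 ⇒ 1. The O12–Si and C12–O bonds are cut, leaving a chiral-pool enone that supplies C7 with the correct absolute configuration and the whole carbon skeleton of ring B.

## Other disconnections considered

Alternative 1: The C6–C7 bond is cut and O6 is joined to C13, leading to the thirteen-membered bis-allylic ether A1, in which the lactone is a butenolide (C7=C11). In the forward direction, deprotonation at C6 starts a [2,3]-Wittig shift that forms C6–C7, releases the C11=C13 methylene and the C6 alkoxide, and contracts the ring to the 6-hydroxy core A2.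
- In its favour: one step would create a skeletal bond, two stereocentres and the exocyclic methylene, and A2 is a single acylation away from 36. On post-key-step economy it is clearly better than the chosen plan (one step against five).
- It is the equal of the chosen plan in avoiding a direct ten-membered cyclisation, since it contracts a larger ring.
- Against it: C6–H must be removed while the butenolide γ-hydrogen at C8 and the C13 methylene are at least as acidic. A [1,2]-shift can compete. C6 and C7 would be set by a macrocyclic transition state with no clear bias relative to C8. The product alkoxide sits next to a newly formed Michael acceptor.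
- Comparison: A1 already needs the furanone, the Z-alkene and a macrocyclic ether closure, so its front end is unlikely to be shorter. The chosen plan takes C7 from the chiral pool and sets C6 by reagent, using an oxidative two-electron fragmentation instead of an anionic pericyclic step under strong base.

Alternative 2: The C2–C3 and C4–C5 bonds are traced back to the cyclooctenone A3, which carries a 1-propynyl ether on O10. In the forward direction, irradiation joins C2 to C3 and C5 to C4 (closing the oxygen five-membered ring and a cyclobutene). Conrotatory opening of the C2–C5 bond then expands the eight-membered ring to the ten-membered core A4.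
- In its favour: the furanone bridge, both ring alkenes and the two-carbon expansion arise in one operation. Conrotatory opening of a cis-fused cyclobutene gives one E and one Z alkene in the larger ring, which is exactly what the furanone-locked C2=C3 and the Z C4=C5 need. On this point it is better than the chosen plan, which needs two steps (cleavage, then cyclodehydration). A4 also already holds the lactone.
- Against it: A3 is itself a medium ring carrying four stereocentres and a trans-fused α-methylene lactone. A tertiary ynol ether must be made on an α-ketol. The photochemistry has to beat Z/E isomerisation of the cyclooctenone, cycloaddition at the methylene lactone and crossed regiochemistry.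
- Comparison: the chosen plan replaces the medium-ring problem by six-membered-ring chemistry; this alternative only moves it from ten to eight. Any steps saved at the end are likely spent in reaching A3.

Alternative 3: The C8–C9 bond is cut, leading to the aldehyde A5, in which the furanone is masked as a cyclopropanated siloxyfuran (C9 bridging C1 and C10). In the forward direction, TiCl4 activates the C8 aldehyde, the C1–C9 cyclopropane bond opens onto it, and the ten-membered ring closes with return of the C1 ketone, giving the hydroxy malonate A6.
- In its favour: the furanone and C10 are in place before ring closure, strain release drives the step, and the homoenolate forms without base. The key step makes a skeletal bond and the C8 carbinol at once, which the chosen key step does not; on that point it is the better.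
- Against it: it is a true macrocyclisation with the entropic and transannular cost the chosen plan avoids. C8 would be set by 1,2-induction from an epimerisable α-branched aldehyde. TiCl4 meets an allylic silyl ether. C10 would have to come from a face-selective cyclopropanation of a flat furan and not from the chiral pool.
- Comparison: after A6 the malonate still needs lactonisation, decarboxylation and methylenation in addition to the side chain, so the endgame is longer than the five steps of the chosen plan.

Key step: step 16

Remarks on the chemistry and assumptions: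
- Germacrane numbering of 36 is used for every intermediate: C1 is the carvone carbonyl carbon, C10 the methyl-bearing carbon, C7 the carbon bearing the C11–C13 unit.
- The configurations at C7, C8 and C10 of 23 and 24 map atom for atom onto 36, the glycol of 23 is cis and C4=C5 is Z; no structure needed correction.
- But-3-yn-2-ol is used as the alkyne because it already contains C2; this saves two steps over a propargyl alcohol route. The racemate would serve equally, since the carbinol centre is oxidised in step 14.
- The carbinol configurations at C1 in 11 and at C6 in 15 are drawn as the expected epimers, but both centres become carbonyls and their configuration is inconsequential.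
- D-(−)-diethyl tartrate is chosen on the empirical rule that L-(+)-tartrate gives (2S,3S)-epoxides from (E)-2-alkenols.
- The catalyst enantiomer in step 18 is chosen by trial; the alkenyl arm of the C6 ketone is assumed to act as the large group.

## Route

Step 1
Reactants: 1 (R)-carvone
Product: 2 10-hydroxycarvone
Conditions: SeO2 (0.5 equiv), t-BuOOH, CH2Cl2, rt
Reagents that add atoms: tert-butyl hydroperoxide, CC(C)(C)OO (its oxygen is relayed through SeO2, O=[Se]=O)
Why: Allylic oxidation by SeO2 (ene reaction, then [2,3]-shift) takes place at the electron-rich 1,1-disubstituted alkene and not at the enone, and at the methyl group faster than at the C7 methine; C7 is not touched.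

Step 2
Reactants: 2 10-hydroxycarvone
Product: 3 10-(tert-butyldimethylsilyloxy)carvone
Conditions: TBSCl, imidazole, CH2Cl2, 0 °C → rt
Reagents that add atoms: tert-butyldimethylsilyl chloride, CC(C)(C)[Si](C)(C)Cl
Why: Standard silylation of the only hydroxyl; the ether must last until step 23.

Step 3
Reactants: 3 10-(tert-butyldimethylsilyloxy)carvone
Product: 5 linear trimethylsilyl dienol ether, via bromomagnesium dienolate 4 (not isolated)
Conditions: MeMgBr (1.2 equiv), FeCl3 (5 mol%), Et2O, −20 °C; then Me3SiCl, Et3N, DMPU, −20 °C → rt
Reagents that add atoms: chlorotrimethylsilane, C[Si](C)(C)Cl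
Why: Iron-catalysed deconjugative enolisation (Kharasch reagent) removes a γ-hydrogen at C8 and gives the linear dienolate, which is silylated on oxygen; the C7 stereocentre is not involved.

Step 4
Reactants: 5 linear trimethylsilyl dienol ether
Product: 8 8-hydroxy enone, via endoperoxide 6 (not isolated), via γ-hydroperoxy enone 7 (not isolated)
Conditions: O2, visible light, 5,10,15,20-tetraphenylporphyrin (cat.), CH2Cl2, −78 °C; then MeOH, PPh3, −78 °C → rt
Reagents that add atoms: dioxygen, O=O
Why: Singlet-oxygen [4+2] cycloaddition to the cyclohexa-1,3-diene can place oxygen only on C8 and C1, and does so anti to the substituent on the adjacent C7. Methanolysis of the silyl peroxyketal returns the enone, and PPh3 reduces the allylic hydroperoxide, so the C8 hydroxyl is trans to the C7 side chain.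

Step 5
Reactants: 8 8-hydroxy enone
Product: 9 9,10-epoxy-8-hydroxy ketone
Conditions: H2O2 (30% aq.), NaOH (0.3 equiv), MeOH, −10 °C
Reagents that add atoms: hydrogen peroxide, OO
Why: In this Weitz–Scheffer epoxidation the hydroperoxide adds to C9 on the face trans to the C7 substituent, as for carvone itself. That is also the face of the C8 hydroxyl, so the epoxide is cis to O8 and C10 receives its oxygen with the configuration of 36.

Step 6
Reactants: 9 9,10-epoxy-8-hydroxy ketone
Product: 10 9,10-epoxy-8-silyloxy ketone
Conditions: TBSOTf, 2,6-lutidine, CH2Cl2, −78 °C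
Reagents that add atoms: tert-butyldimethylsilyl triflate, CC(C)(C)[Si](C)(C)OS(=O)(=O)C(F)(F)F
Why: Low-temperature silylation of the hindered secondary alcohol with a hindered base leaves the epoxy ketone intact.

Step 7
Reactants: 10 9,10-epoxy-8-silyloxy ketone
Product: 11 1,10-diol
Conditions: LiBHEt3 (4 equiv), THF, 0 → 40 °C; then H2O
Reagents that add atoms: none
Why: The hydride first reduces the ketone and then opens the trisubstituted epoxide by SN2 attack at the secondary carbon C9, anti to the epoxide oxygen. The tertiary C10–O bond is kept with its configuration and C9 becomes the methylene.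

Step 8
Reactants: 11 1,10-diol
Product: 12 10-hydroxy 1-ketone
Conditions: IBX (2-iodoxybenzoic acid), DMSO, rt
Reagents that add atoms: none
Why: IBX oxidises the secondary C1 alcohol of a secondary/tertiary 1,2-diol to the α-hydroxy ketone without C–C cleavage.

Step 9
Reactants: 12 10-hydroxy 1-ketone
Product: 13 10-triethylsilyloxy 1-ketone
Conditions: Et3SiOTf, 2,6-lutidine, CH2Cl2, −78 → 0 °C
Reagents that add atoms: triethylsilyl triflate, CC[Si](CC)(CC)OS(=O)(=O)C(F)(F)F
Why: Silyl triflate silylation of the only free (tertiary) hydroxyl; O10 is blocked here, before any other tertiary alcohol exists, so that later only the C1/C6 glycol is free.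

Step 10
Reactants: 13 10-triethylsilyloxy 1-ketone
Product: 15 6-hydroxy 1-ketone, via potassium enolate 14 (not isolated)
Conditions: KN(SiMe3)2, THF, −78 °C; then 2-(phenylsulfonyl)-3-phenyloxaziridine, −78 °C; aq. NH4Cl
Reagents that add atoms: 2-(phenylsulfonyl)-3-phenyloxaziridine, O=S(=O)(c1ccccc1)N1OC1c1ccccc1
Why: Davis enolate hydroxylation; C10 is quaternary, so the ketone can enolise only towards C6. Oxygen should enter trans to the C7 substituent, which is irrelevant because C6 becomes a carbonyl.

Step 11
Reactants: 15 6-hydroxy 1-ketone
Product: 16 1,6-dione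
Conditions: Dess–Martin periodinane, NaHCO3, CH2Cl2, 0 °C; filtered, concentrated cold and used at once
Reagents that add atoms: none
Why: Dess–Martin oxidation of the α-hydroxy ketone to the 1,2-diketone under buffered, non-aqueous conditions; the dione is not stored, so that enolisation towards C7 has no time to occur.

Step 12
Reactants: 17 (R)-but-3-yn-2-ol
Product: 19 (2R,3Z)-4-iodo-3-methylbut-3-en-2-ol, via vinylmagnesium alkoxide 18 (not isolated)
Conditions: MeMgBr (3 equiv), CuI (10 mol%), THF, −10 °C → rt; then I2, −30 °C
Reagents that add atoms: methylmagnesium bromide, C[Mg]Br; iodine, II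
Why: Alkoxide-directed, copper-catalysed anti carbomagnesiation of the propargylic alcohol puts the methyl on the carbon next to the carbinol and magnesium on the terminus, cis to the alkoxide (five-membered chelate). Iodinolysis with retention gives the Z-iodide.

Step 13
Reactants: 16 1,6-dione; 19 (2R,3Z)-4-iodo-3-methylbut-3-en-2-ol
Product: 21 C6 adduct, via dilithio reagent 20 (not isolated)
Conditions: 19 (2.5 equiv), t-BuLi (3 equiv per 19), Et2O, −78 °C; CeCl3, THF, −78 °C; then 16, −78 °C; aq. NH4Cl
Reagents that add atoms: none
Why: Iodine–lithium exchange keeps the Z geometry, and transmetalation to cerium gives a weakly basic reagent that adds to the dione faster than it enolises it. Attack should go to C6, because C1 is shielded by the quaternary C10, and from the face opposite the C7 substituent, which puts C5 trans and O6 cis to the C7 side chain.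

Step 14
Reactants: 21 C6 adduct
Product: 22 6-hydroxy 1,3-dione
Conditions: MnO2, CH2Cl2, rt
Reagents that add atoms: none
Why: MnO2 oxidises only the secondary allylic alcohol and leaves the tertiary allylic C6 hydroxyl; the Z-γ-hydroxy enone may rest partly as its five-membered hemiketal, which base reopens in the next step.

Step 15
Reactants: 22 6-hydroxy 1,3-dione
Product: 23 cis-1,6-dihydroxy decalin enone
Conditions: LiN(SiMe3)2 (2.5 equiv), THF, −78 → −30 °C; AcOH, −78 °C
Reagents that add atoms: none
Why: Intramolecular aldol reaction (6-enolexo-exo-trig): the kinetic methyl-ketone enolate at C2 adds to the C1 ketone, which has no α-hydrogen. Lithium bridging between the C6 alkoxide and the C1 carbonyl, together with the Z-alkene tether, delivers C2 to the face of C1 on the side of C5, giving the cis-fused ring A and the cis C1/C6 diol.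

Step 16
Reactants: 23 cis-1,6-dihydroxy decalin enone
Product: 24 ten-membered 1,3,6-trione
Conditions: Pb(OAc)4 (1.05 equiv), K2CO3, toluene, 5 °C, 15 min
Reagents that add atoms: none
Why: Both tertiary hydroxyls exchange for acetate on lead and, being cis on the ring fusion, close a five-membered cyclic lead diester; this collapses in one concerted two-electron step in which the C1–C6 σ bond breaks, both C–O bonds become C=O and tetravalent lead leaves as divalent Pb(OAc)2. The closest known reaction type is the Criegee cleavage of ring-fusion cis-1,2-diols of bicyclo[4.4.0] systems to cyclodecanediones. No ring-closing bond is made: the ten-membered ring appears by scission of the bond shared by rings A and B, so no medium-ring cyclisation penalty is paid. No stereocentre is created; the two carbinol centres disappear, C7, C8 and C10 are not involved, and the Z geometry of C4=C5 is carried over from the cyclohexenone. Chemoselectivity rests on 23 having a single free 1,2-diol, since O10 carries the triethylsilyl group and O8 and O12 are silylated. Solid K2CO3 takes up the acetic acid so that the C7–H next to the new C6 ketone and the β-silyloxy group at C8 see neither acid nor base, and one equivalent of oxidant at 5 °C keeps the enolisable C1/C3 diketone from being acetoxylated.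

Step 17
Reactants: 24 ten-membered 1,3,6-trione
Product: 25 furanone 6-ketone
Conditions: p-TsOH·H2O (0.1 equiv), CH2Cl2, 0 °C → rt
Reagents that add atoms: none
Why: Acid-catalysed cyclodehydration of an α'-silyloxy 1,3-diketone to a 3(2H)-furanone: O10 attacks the activated C3 carbonyl (5-exo-trig), the silyl group leaves from the oxonium as Et3SiOH and water is lost across C2–C3. The TBS ethers have no such intramolecular assistance and no external nucleophile is present.

Step 18
Reactants: 25 furanone 6-ketone
Product: 26 (6R)-furanone alcohol
Conditions: 2-methyl-CBS-oxazaborolidine [1-methyl-3,3-diphenyltetrahydro-1H,3H-pyrrolo[1,2-c][1,3,2]oxazaborole] (0.5 equiv, as the single enantiomer that gives 26), catecholborane, toluene, −78 °C; then MeOH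
Reagents that add atoms: none
Why: Corey–Bakshi–Shibata reduction: the C6 dienone carbonyl is more electrophilic than the vinylogous ester at C1, and catecholborane at low temperature does not hydroborate the alkenes. With the alkenyl arm as the large group, the appropriate catalyst enantiomer should deliver hydride to the face that gives the 6R carbinol.

Step 19
Reactants: 27 tiglic acid
Product: 28 tiglyl alcohol
Conditions: LiAlH4, Et2O, 0 °C
Reagents that add atoms: none
Why: Hydride reduction of the unsaturated acid to the allylic alcohol with the E geometry unchanged.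

Step 20
Reactants: 28 tiglyl alcohol
Product: 29 (2R,3R)-epoxy alcohol
Conditions: Ti(OiPr)4 (10 mol%), D-(−)-diethyl tartrate (12 mol%), t-BuOOH, 4 Å molecular sieves, CH2Cl2, −20 °C
Reagents that add atoms: tert-butyl hydroperoxide, CC(C)(C)OO
Why: Sharpless asymmetric epoxidation; the D-tartrate delivers oxygen to the face of the E-allylic alcohol that gives the (2R,3R)-epoxide, setting both side-chain centres, with the two methyl groups cis as in the alkene.

Step 21
Reactants: 29 (2R,3R)-epoxy alcohol
Product: 30 (2S,3R)-2,3-dimethyloxirane-2-carboxylic acid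
Conditions: TEMPO (2,2,6,6-tetramethylpiperidin-1-oxyl, 10 mol%), PhI(OAc)2 (2.2 equiv), MeCN/H2O, rt
Reagents that add atoms: water, O
Why: Oxoammonium oxidation of the primary alcohol through the aldehyde hydrate to the acid under near-neutral conditions that spare the oxirane; the C2 descriptor changes from R to S only because of the priority change.

Step 22
Reactants: 26 (6R)-furanone alcohol; 30 (2S,3R)-2,3-dimethyloxirane-2-carboxylic acid
Product: 32 6-O-acyl bis-silyl ether, via mixed anhydride 31 (not isolated)
Conditions: 30, 2,4,6-trichlorobenzoyl chloride, Et3N, toluene, rt; then 26, 4-(dimethylamino)pyridine, toluene, rt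
Reagents that add atoms: none
Why: Yamaguchi esterification: the hindered mixed anhydride transfers only the glycidic acyl group to the secondary allylic alcohol with retention at C6. The acid has no α-hydrogen, so it cannot epimerise.

Step 23
Reactants: 32 6-O-acyl bis-silyl ether
Product: 33 6-O-acyl 8,12-diol
Conditions: HF·pyridine, pyridine, THF, 0 °C → rt
Reagents that add atoms: none
Why: Buffered acidic fluoride removes the primary and the secondary TBS ether without generating an alkoxide, so the C6 ester cannot migrate to O8 and the oxirane and furanone are not attacked.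

Step 24
Reactants: 33 6-O-acyl 8,12-diol
Product: 36 target furanone germacranolide, via enal 34 (not isolated), via lactol 35 (not isolated)
Conditions: TEMPO (20 mol%), PhI(OAc)2 (2.5 equiv), CH2Cl2, rt
Reagents that add atoms: none
Why: Oxidative lactonisation: the oxoammonium oxidises the primary allylic alcohol much faster than the secondary O8–H. The enal is trapped by O8 as the five-membered lactol, which is oxidised on to the α-methylene lactone; C7 and C8 are unchanged, so the lactone is trans-fused.

## Compound list

1 | (R)-carvone, (5R)-2-methyl-5-(prop-1-en-2-yl)cyclohex-2-en-1-one | CC1=CC[C@H](CC1=O)C(=C)C | starting material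
2 | 10-hydroxycarvone, (5R)-5-(3-hydroxyprop-1-en-2-yl)-2-methylcyclohex-2-en-1-one | C=C(CO)[C@@H]1CC=C(C)C(=O)C1 | intermediate
3 | 10-(tert-butyldimethylsilyloxy)carvone | C=C(CO[Si](C)(C)C(C)(C)C)[C@@H]1CC=C(C)C(=O)C1 | intermediate
4 | bromomagnesium dienolate of 3 (linear, C1=C10 and C8=C9) | C=C(CO[Si](C)(C)C(C)(C)C)[C@@H]1C=CC(C)=C(O[Mg]Br)C1 | intermediate
5 | linear trimethylsilyl dienol ether (1-silyloxy-cyclohexa-1,3-diene) | C=C(CO[Si](C)(C)C(C)(C)C)[C@@H]1C=CC(C)=C(O[Si](C)(C)C)C1 | intermediate
6 | endoperoxide bridging C1 and C8, anti to the C7 side chain | C=C(CO[Si](C)(C)C(C)(C)C)[C@H]1C[C@]2(O[Si](C)(C)C)OO[C@H]1C=C2C | intermediate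
7 | γ-hydroperoxy enone (OOH on C8, trans to the C7 side chain) | C=C(CO[Si](C)(C)C(C)(C)C)[C@@H]1[C@@H](OO)C=C(C)C(=O)C1 | intermediate
8 | 8-hydroxy enone, (4S,5R)-4-hydroxy-2-methyl-5-[3-(tert-butyldimethylsilyloxy)prop-1-en-2-yl]cyclohex-2-en-1-one | C=C(CO[Si](C)(C)C(C)(C)C)[C@@H]1[C@@H](O)C=C(C)C(=O)C1 | intermediate
9 | 9,10-epoxy-8-hydroxy ketone (epoxide cis to O8, trans to the C7 side chain) | C=C(CO[Si](C)(C)C(C)(C)C)[C@@H]1[C@@H](O)[C@H]2O[C@@]2(C)C(=O)C1 | intermediate
10 | 9,10-epoxy-8-silyloxy ketone (8-O-TBS ether of 9) | C=C(CO[Si](C)(C)C(C)(C)C)[C@@H]1[C@@H](O[Si](C)(C)C(C)(C)C)[C@H]2O[C@@]2(C)C(=O)C1 | intermediate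
11 | 1,10-diol (O8 and O12 as TBS ethers; O10 cis to O8; C1 carbinol drawn cis to O10) | C=C(CO[Si](C)(C)C(C)(C)C)[C@@H]1[C@@H](O[Si](C)(C)C(C)(C)C)C[C@@](C)(O)[C@@H](O)C1 | intermediate
12 | 10-hydroxy 1-ketone | C=C(CO[Si](C)(C)C(C)(C)C)[C@@H]1[C@@H](O[Si](C)(C)C(C)(C)C)C[C@@](C)(O)C(=O)C1 | intermediate
13 | 10-triethylsilyloxy 1-ketone | C=C(CO[Si](C)(C)C(C)(C)C)[C@@H]1[C@@H](O[Si](C)(C)C(C)(C)C)C[C@@](C)(O[Si](CC)(CC)CC)C(=O)C1 | intermediate
14 | potassium enolate of 13 (C1=C6) | C=C(CO[Si](C)(C)C(C)(C)C)[C@@H]1[C@@H](O[Si](C)(C)C(C)(C)C)C[C@@](C)(O[Si](CC)(CC)CC)C(O[K])=C1 | intermediate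
15 | 6-hydroxy 1-ketone (O6 drawn trans to the C7 side chain) | C=C(CO[Si](C)(C)C(C)(C)C)[C@@H]1[C@@H](O[Si](C)(C)C(C)(C)C)C[C@@](C)(O[Si](CC)(CC)CC)C(=O)[C@H]1O | intermediate
16 | 1,6-dione | C=C(CO[Si](C)(C)C(C)(C)C)[C@@H]1[C@@H](O[Si](C)(C)C(C)(C)C)C[C@@](C)(O[Si](CC)(CC)CC)C(=O)C1=O | intermediate
17 | (R)-but-3-yn-2-ol | C#C[C@@H](C)O | starting material
18 | vinylmagnesium alkoxide chelate (five-membered oxamagnesacycle) | C[C@H]1O[Mg]C=C1C | intermediate
19 | (2R,3Z)-4-iodo-3-methylbut-3-en-2-ol | I/C=C(C)\[C@@H](C)O | intermediate
20 | dilithio reagent from 19 (Z-alkenyllithium lithium alkoxide, then transmetalated to cerium) | [Li]/C=C(C)\[C@@H](C)O[Li] | intermediate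
21 | C6 adduct: 1-ketone with tertiary C6 hydroxyl and Z-alkenyl chain bearing the C3 carbinol | C=C(CO[Si](C)(C)C(C)(C)C)[C@@H]1[C@@H](O[Si](C)(C)C(C)(C)C)C[C@@](C)(O[Si](CC)(CC)CC)C(=O)[C@@]1(O)/C=C(C)\[C@@H](C)O | intermediate
22 | 6-hydroxy 1,3-dione (Z-enone methyl ketone on C6) | C=C(CO[Si](C)(C)C(C)(C)C)[C@@H]1[C@@H](O[Si](C)(C)C(C)(C)C)C[C@@](C)(O[Si](CC)(CC)CC)C(=O)[C@@]1(O)/C=C(C)\C(C)=O | intermediate
23 | cis-1,6-dihydroxy decalin enone (1,6-cyclo form of the ring) | C=C(CO[Si](C)(C)C(C)(C)C)[C@@H]1[C@@H](O[Si](C)(C)C(C)(C)C)C[C@@](C)(O[Si](CC)(CC)CC)[C@@]2(O)CC(=O)C(C)=C[C@@]12O | intermediate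
24 | ten-membered 1,3,6-trione with Z enone | C=C(CO[Si](C)(C)C(C)(C)C)[C@@H]1[C@@H](O[Si](C)(C)C(C)(C)C)C[C@@](C)(O[Si](CC)(CC)CC)C(=O)CC(=O)/C(C)=C\C1=O | intermediate
25 | furanone 6-ketone (O8 and O12 as TBS ethers) | C=C(CO[Si](C)(C)C(C)(C)C)[C@@H]1[C@@H](O[Si](C)(C)C(C)(C)C)C[C@@]2(C)OC(=CC2=O)/C(C)=C\C1=O | intermediate
26 | (6R)-furanone alcohol | C=C(CO[Si](C)(C)C(C)(C)C)[C@@H]1[C@@H](O[Si](C)(C)C(C)(C)C)C[C@@]2(C)OC(=CC2=O)/C(C)=C\[C@H]1O | intermediate
27 | tiglic acid, (E)-2-methylbut-2-enoic acid | C/C=C(\C)C(=O)O | starting material
28 | tiglyl alcohol, (E)-2-methylbut-2-en-1-ol | C/C=C(\C)CO | intermediate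
29 | [(2R,3R)-2,3-dimethyloxiran-2-yl]methanol | OC[C@@]1(C)O[C@@H]1C | intermediate
30 | (2S,3R)-2,3-dimethyloxirane-2-carboxylic acid | OC(=O)[C@@]1(C)O[C@@H]1C | intermediate
31 | mixed anhydride of 30 with 2,4,6-trichlorobenzoic acid | O=C(OC(=O)[C@@]1(C)O[C@@H]1C)c1c(Cl)cc(Cl)cc1Cl | intermediate
32 | 6-O-acyl bis-silyl ether | C=C(CO[Si](C)(C)C(C)(C)C)[C@@H]1[C@@H](O[Si](C)(C)C(C)(C)C)C[C@@]2(C)OC(=CC2=O)/C(C)=C\[C@H]1OC(=O)[C@@]3(C)O[C@@H]3C | intermediate
33 | 6-O-acyl 8,12-diol | C=C(CO)[C@@H]1[C@@H](O)C[C@@]2(C)OC(=CC2=O)/C(C)=C\[C@H]1OC(=O)[C@@]3(C)O[C@@H]3C | intermediate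
34 | enal (C12 aldehyde, O8–H free) | C=C(C=O)[C@@H]1[C@@H](O)C[C@@]2(C)OC(=CC2=O)/C(C)=C\[C@H]1OC(=O)[C@@]3(C)O[C@@H]3C | intermediate
35 | lactol (C12 hemiacetal with O8, both anomers) | C=C1C(O)O[C@H]2C[C@@]3(C)OC(=CC3=O)/C(C)=C\[C@@H](OC(=O)[C@@]4(C)O[C@@H]4C)[C@H]12 | intermediate
36 | target (6R,7R,8S,10R; Z-4,5; 8,12-olide; 6-O-[(2S,3R)-2,3-dimethyloxirane-2-carbonyl]) | C=C1C(=O)O[C@H]2C[C@@]3(C)OC(=CC3=O)/C(C)=C\[C@@H](OC(=O)[C@@]3(C)O[C@@H]3C)[C@H]12 | target

## Step count and least certain steps

Total step count: 24. Longest linear sequence: 20 steps (steps 1–11, 13–18 and 22–24, from 1 to 36). Step 12 and steps 19–21 are side branches.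

Step 16 (key step). Most likely to go wrong: once the ring opens, the enolisable C1/C3 diketone can be acetoxylated by remaining oxidant, or C2 can add across the ring to the new C6 ketone. Fallback, from 23 back to 24: the C3 ketone is removed from play before the cleavage. Reduction with NaBH4/CeCl3 should give the C3 allylic alcohol F1. Et3SiCl/imidazole should silylate only this secondary hydroxyl, giving the 3-O-triethylsilyl ether F2. Glycol cleavage with Pb(OAc)4 then gives the ten-membered 1,6-dione F3, which has no 1,3-diketone. PPTS in MeOH at 0 °C should remove the secondary allylic silyl ether and not the tertiary one, giving the 3-hydroxy dione F4. Dess–Martin oxidation returns to the route at 24.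

Step 13. Most likely to go wrong: the dione tautomerises to the C6 enol before or during the addition, which erases C7 and opens the way to β-elimination of the C8 silyloxy group; attack at C1 may also compete. Fallback, from 15 back to 22: the C1 carbonyl is taken to a protected alcohol so that no 1,2-dione is ever formed. Acetylation gives the 6-acetate F5. NaBH4 gives the 1-hydroxy 6-acetate F6. Me3SiOTf/2,6-lutidine gives the 1-O-trimethylsilyl 6-acetate F7. DIBAL-H at −78 °C removes the acetate to give the 1-O-trimethylsilyl 6-alcohol F8. Dess–Martin oxidation gives the 1-O-trimethylsilyl 6-ketone F9. The cerium reagent from 20 adds to give the protected adduct F10. K2CO3 in MeOH removes the trimethylsilyl group and leaves the tertiary triethylsilyl ether, giving the 1,3,6-triol F11. Dess–Martin oxidation of both secondary alcohols returns to the route at 22.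

Step 4. Most likely to go wrong: base-type dehydration of the allylic hydroperoxide to the ene-dione, an ene reaction at the side-chain alkene, or insufficient facial selectivity in the cycloaddition. Fallback, from 5 back to 8: oxygen is transferred by epoxidation and not by cycloaddition. Dimethyldioxirane in acetone at −78 °C should epoxidise the distal C8=C9 bond of the dienol ether; silyl-assisted opening gives the 8-O-trimethylsilyl ether F12, and K2CO3/MeOH returns to the route at 8.

Step 7. Most likely to go wrong: slow or misdirected epoxide opening, because backside attack at C9 requires the conformer with the C7 substituent axial, so attack at C10 or incomplete reaction may compete.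

Step 17. Most likely to go wrong: loss of the primary allylic silyl ether competing with loss of the tertiary one, or acid-induced transannular aldol before the furanone closes. Fallback, from 24 to 36, with the endgame reordered so that no silyl ether has to be kept. HF·pyridine removes all three silyl groups and closes the furanone, giving the desilylated furanone ketone F13. TEMPO/PhI(OAc)2 gives the 6-oxo lactone F14. Reduction with the oxazaborolidine of the required handedness and catecholborane gives the 6-hydroxy lactone F15. Yamaguchi esterification with 30 gives 36.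

Step 18. Most likely to go wrong: hydride delivery to the other face, since both groups flanking the C6 carbonyl are large and the ring conformation may override the catalyst; conjugate reduction of the dienone is a lesser risk. Fallback, from 25 back to 32: if the reduction gives the (6S)-alcohol F16 (it can be made deliberately with the catalyst enantiomer that favours 6S), Mitsunobu esterification with 30 (PPh3, diisopropyl azodicarboxylate) inverts C6 and returns to the route at 32.

## Further compounds

F1 | step 16 | C3 allylic alcohol of 23 (C3 epimers) | C=C(CO[Si](C)(C)C(C)(C)C)[C@@H]1[C@@H](O[Si](C)(C)C(C)(C)C)C[C@@](C)(O[Si](CC)(CC)CC)[C@@]2(O)CC(O)C(C)=C[C@@]12O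
F2 | step 16 | 3-O-triethylsilyl ether of F1 | C=C(CO[Si](C)(C)C(C)(C)C)[C@@H]1[C@@H](O[Si](C)(C)C(C)(C)C)C[C@@](C)(O[Si](CC)(CC)CC)[C@@]2(O)CC(O[Si](CC)(CC)CC)C(C)=C[C@@]12O
F3 | step 16 | ten-membered 1,6-dione with 3-O-triethylsilyl group | C=C(CO[Si](C)(C)C(C)(C)C)[C@@H]1[C@@H](O[Si](C)(C)C(C)(C)C)C[C@@](C)(O[Si](CC)(CC)CC)C(=O)CC(O[Si](CC)(CC)CC)/C(C)=C\C1=O
F4 | step 16 | 3-hydroxy ten-membered 1,6-dione | C=C(CO[Si](C)(C)C(C)(C)C)[C@@H]1[C@@H](O[Si](C)(C)C(C)(C)C)C[C@@](C)(O[Si](CC)(CC)CC)C(=O)CC(O)/C(C)=C\C1=O
F5 | step 13 | 6-acetate of 15 | C=C(CO[Si](C)(C)C(C)(C)C)[C@@H]1[C@@H](O[Si](C)(C)C(C)(C)C)C[C@@](C)(O[Si](CC)(CC)CC)C(=O)[C@H]1OC(C)=O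
F6 | step 13 | 1-hydroxy 6-acetate (C1 epimers) | C=C(CO[Si](C)(C)C(C)(C)C)[C@@H]1[C@@H](O[Si](C)(C)C(C)(C)C)C[C@@](C)(O[Si](CC)(CC)CC)C(O)[C@H]1OC(C)=O
F7 | step 13 | 1-O-trimethylsilyl 6-acetate | C=C(CO[Si](C)(C)C(C)(C)C)[C@@H]1[C@@H](O[Si](C)(C)C(C)(C)C)C[C@@](C)(O[Si](CC)(CC)CC)C(O[Si](C)(C)C)[C@H]1OC(C)=O
F8 | step 13 | 1-O-trimethylsilyl 6-alcohol | C=C(CO[Si](C)(C)C(C)(C)C)[C@@H]1[C@@H](O[Si](C)(C)C(C)(C)C)C[C@@](C)(O[Si](CC)(CC)CC)C(O[Si](C)(C)C)[C@H]1O
F9 | step 13 | 1-O-trimethylsilyl 6-ketone | C=C(CO[Si](C)(C)C(C)(C)C)[C@@H]1[C@@H](O[Si](C)(C)C(C)(C)C)C[C@@](C)(O[Si](CC)(CC)CC)C(O[Si](C)(C)C)C1=O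
F10 | step 13 | protected C6 adduct | C=C(CO[Si](C)(C)C(C)(C)C)[C@@H]1[C@@H](O[Si](C)(C)C(C)(C)C)C[C@@](C)(O[Si](CC)(CC)CC)C(O[Si](C)(C)C)[C@@]1(O)/C=C(C)\[C@@H](C)O
F11 | step 13 | 1,3,6-triol | C=C(CO[Si](C)(C)C(C)(C)C)[C@@H]1[C@@H](O[Si](C)(C)C(C)(C)C)C[C@@](C)(O[Si](CC)(CC)CC)C(O)[C@@]1(O)/C=C(C)\[C@@H](C)O
F12 | step 4 | 8-O-trimethylsilyl ether of 8 | C=C(CO[Si](C)(C)C(C)(C)C)[C@@H]1[C@@H](O[Si](C)(C)C)C=C(C)C(=O)C1
F13 | step 17 | desilylated furanone 6-ketone 8,12-diol | C=C(CO)[C@@H]1[C@@H](O)C[C@@]2(C)OC(=CC2=O)/C(C)=C\C1=O
F14 | step 17 | 6-oxo α-methylene lactone | C=C1C(=O)O[C@H]2C[C@@]3(C)OC(=CC3=O)/C(C)=C\C(=O)[C@H]12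
F15 | step 17 | 6-hydroxy α-methylene lactone (6-deacyl 36) | C=C1C(=O)O[C@H]2C[C@@]3(C)OC(=CC3=O)/C(C)=C\[C@@H](O)[C@H]12
F16 | step 18 | (6S)-epimer of 26 | C=C(CO[Si](C)(C)C(C)(C)C)[C@@H]1[C@@H](O[Si](C)(C)C(C)(C)C)C[C@@]2(C)OC(=CC2=O)/C(C)=C\[C@@H]1O
A1 | alternative 1 | thirteen-membered bis-allylic ether with butenolide | O=C1O[C@H]2C[C@@]3(C)OC(=CC3=O)/C(C)=C\COCC1=C2
A2 | alternative 1 | 6-hydroxy core (same compound as F15) | C=C1C(=O)O[C@H]2C[C@@]3(C)OC(=CC3=O)/C(C)=C\[C@@H](O)[C@H]12
A3 | alternative 2 | cyclooctenone with 1-propynyl ether on O10 | C=C1C(=O)O[C@H]2C[C@@](C)(OC#CC)C(=O)/C=C\[C@@H](O[Si](C)(C)C(C)(C)C)[C@H]12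
A4 | alternative 2 | 6-O-TBS furanone germacranolide core | C=C1C(=O)O[C@H]2C[C@@]3(C)OC(=CC3=O)/C(C)=C\[C@@H](O[Si](C)(C)C(C)(C)C)[C@H]12
A5 | alternative 3 | cyclopropanated siloxyfuran aldehyde | COC(=O)C(C(=O)OC)[C@H](C=O)[C@H](O[Si](C)(C)C(C)(C)C)/C=C(C)\C1=C[C@@]2(O[Si](C)(C)C)C[C@@]2(C)O1
A6 | alternative 3 | ten-membered furanone 8-hydroxy malonate | COC(=O)C(C(=O)OC)[C@@H]1[C@@H](O)C[C@@]2(C)OC(=CC2=O)/C(C)=C\[C@H]1O[Si](C)(C)C(C)(C)C
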